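**Plan**

- Retrosynthesis: the C3–C4 bond is cut first (C4 methyl as bis(phenylsulfonyl)methane), then the C3–aryl bond to chromene unit B (aryl Grignard reagent plus enal, acetate on C3), then the C1–aryl bond to unit A (aryllithium plus 3-(dimethylamino)acrolein), and last the pyran ring (phenol plus 3-methylbut-2-enal).
- Forward: the pyran ring is closed once on 4-bromo-3-methoxyphenol and the resulting bromochromene is used twice. The C1–C3 chain is attached to unit A, unit B is added at C3, and C4 is joined last and unmasked to the methyl group.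
- Enabling feature: numbering the butenyl chain C1 (alkene CH on unit A), C2, C3 (stereocentre, on unit B), C4 (methyl), C1 and C3 carry the same 7-methoxy-2,2-dimethyl-2H-chromen-6-yl ring system. Without C4, the C1–C2–C3 unit is therefore a symmetric 1,3-diarylallyl system with enantiotopic ends.
- Stereochemistry: the only stereocentre, C3 (S), is set by a chiral phosphinooxazoline on palladium in the allylic alkylation of the racemic acetate. The E alkene comes from the E enal and is set again by the syn,syn allyl complex.

Key step: step 4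

Assumption: the sense of induction is carried over from 1,3-diphenylallyl acetate, where (S)-phosphinooxazolines are taken to give the (R)-configured bis-sulfone adduct. The (R)-ligand is therefore specified for the (S)-adduct, and the ligand antipode is exchanged if the first run shows the opposite sense.

**Route**

Step 1
Reactants: 1 4-bromo-3-methoxyphenol; 2 3-methylbut-2-enal
Product: 5 6-bromo-7-methoxy-2,2-dimethyl-2H-chromene, via cyclic boronate 3 (not isolated), via ortho-quinone methide 4 (not isolated)
Conditions: PhB(OH)2, AcOH, toluene, reflux, Dean–Stark trap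
Reagents that add atoms: none
Why: Phenylboronic acid templates the ortho-selective condensation of the phenol with the enal through cyclic boronate 3, whose thermal fragmentation gives ortho-quinone methide 4 that closes by oxa-6π electrocyclisation (phenol–enal chromenylation); the phenol position para to the methoxy group is the more nucleophilic and less hindered ortho site, so the linear 6-bromo-7-methoxy isomer is expected.

Step 2
Reactants: 5 6-bromo-7-methoxy-2,2-dimethyl-2H-chromene; 6 (E)-3-(dimethylamino)acrylaldehyde
Product: 9 (E)-3-(7-methoxy-2,2-dimethyl-2H-chromen-6-yl)prop-2-enal, via aryllithium 7 (not isolated), via lithium aminoallyl alkoxide 8 (not isolated)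
Conditions: n-BuLi, THF, −78 °C; then 6, −78 → 0 °C; then 1 M aq. HCl, 0 °C → rt
Reagents that add atoms: water, O
Why: Bromine–lithium exchange gives aryllithium 7, which adds to the carbonyl group of the vinylogous formamide 6, and aqueous acid then removes the hydroxyl group and hydrolyses the vinylogous iminium ion to the thermodynamically preferred E enal (vinylogous Bouveault formylation), the chromene alkene and the aryl ethers being inert to both stages.

Step 3
Reactants: 5 6-bromo-7-methoxy-2,2-dimethyl-2H-chromene; 9 (E)-3-(7-methoxy-2,2-dimethyl-2H-chromen-6-yl)prop-2-enal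
Product: 12 rac-(E)-1,3-bis(7-methoxy-2,2-dimethyl-2H-chromen-6-yl)prop-2-en-1-yl acetate, via Grignard reagent 10 (not isolated), via bromomagnesium allyl alkoxide 11 (not isolated)
Conditions: 5, Mg turnings (I2-activated), THF, 45 °C; then 9, −20 °C; then Ac2O, DMAP (cat.), −20 → 0 °C; aq. NaHCO3; filtration through Et3N-deactivated silica, used promptly
Reagents that add atoms: acetic anhydride, CC(=O)OC(C)=O
Why: Magnesium inserts into the aryl C–Br bond to give Grignard reagent 10, which adds 1,2 to the non-enolisable enal, and bromomagnesium alkoxide 11 is O-acylated in the same flask, so the ionisable diarylallyl alcohol never meets acid (Grignard carbonyl addition with in situ acylation); no stereocontrol is needed because the acetate is used as the racemate, and allylic transposition of the acetate is degenerate in this symmetric system.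

Step 4
Reactants: 12 rac-(E)-1,3-bis(7-methoxy-2,2-dimethyl-2H-chromen-6-yl)prop-2-en-1-yl acetate; 13 bis(phenylsulfonyl)methane
Product: 15 (S,E)-1,3-bis(7-methoxy-2,2-dimethyl-2H-chromen-6-yl)-4,4-bis(phenylsulfonyl)but-1-ene, via allylpalladium acetate complex 14 (not isolated)
Conditions: [Pd(C3H5)Cl]2 (2.5 mol%), (R)-2-[2-(diphenylphosphino)phenyl]-4-isopropyl-4,5-dihydrooxazole ((R)-iPr-PHOX, 6 mol%), Cs2CO3, CH2Cl2, 0 °C
Reagents that add atoms: none
Why: Zerovalent palladium formed from [Pd(C3H5)Cl]2 and the (R)-phosphinooxazoline ionises either enantiomer of 12 with inversion to the same syn,syn 1,3-diarylallyl complex of divalent palladium 14, in which C1 and C3 carry identical chromenyl groups and are enantiotopic. The cesium salt of 13, a soft carbanion, attacks outer-sphere and anti to the metal at the terminus trans to phosphorus, forming only the C3–C4 bond; no ring is closed. This is the Tsuji–Trost asymmetric allylic alkylation of symmetric 1,3-diarylallyl acetates with stabilised carbanions, the bis-sulfone serving as a methide equivalent. The new stereocentre C3 is set by the chiral ligand alone, the (R)-ligand being expected to give the (S)-adduct, and the racemic acetate converges on it. Regioselectivity is not in question because both termini are constitutionally the same, the syn,syn allyl delivers the E alkene, and the hindered gem-dimethyl allylic aryl ether of each chromene should not be ionised. The carbonate buffer and 0 °C hold back the uncatalysed ionisation of the electron-rich acetate, which would give racemic product.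

Step 5
Reactants: 15 (S,E)-1,3-bis(7-methoxy-2,2-dimethyl-2H-chromen-6-yl)-4,4-bis(phenylsulfonyl)but-1-ene
Product: 17 (S,E)-1,3-bis(7-methoxy-2,2-dimethyl-2H-chromen-6-yl)but-1-ene, via monosulfone 16 (not isolated)
Conditions: Mg turnings, MeOH–THF, 0 °C → rt; then sat. aq. NH4Cl
Reagents that add atoms: none
Why: Magnesium in methanol transfers single electrons to the sulfones and cleaves the two C–S bonds one after the other through monosulfone 16, with protonation by the solvent (reductive desulfonylation); the electron-rich styrene and chromene alkenes should not be reduced, and C3–H is not acidic enough under magnesium methoxide to lose its configuration.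

**Compound list**

1 | 4-bromo-3-methoxyphenol | COc1cc(O)ccc1Br | starting material
2 | 3-methylbut-2-enal | CC(C)=CC=O | starting material
3 | 6-bromo-7-methoxy-4-(2-methylprop-1-en-1-yl)-2-phenyl-4H-1,3,2-benzodioxaborinine (racemic) | COc1cc2OB(c3ccccc3)OC(C=C(C)C)c2cc1Br | intermediate
4 | 4-bromo-3-methoxy-6-(3-methylbut-2-en-1-ylidene)cyclohexa-2,4-dien-1-one (ortho-quinone methide) | O=C1C=C(OC)C(Br)=CC1=CC=C(C)C | intermediate
5 | 6-bromo-7-methoxy-2,2-dimethyl-2H-chromene | COc1cc2c(cc1Br)C=CC(C)(C)O2 | intermediate
6 | (E)-3-(dimethylamino)acrylaldehyde | CN(C)/C=C/C=O | starting material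
7 | (7-methoxy-2,2-dimethyl-2H-chromen-6-yl)lithium | COc1cc2c(cc1[Li])C=CC(C)(C)O2 | intermediate
8 | lithium (E)-3-(dimethylamino)-1-(7-methoxy-2,2-dimethyl-2H-chromen-6-yl)prop-2-en-1-olate (racemic) | COc1cc2c(cc1C([O-])/C=C/N(C)C)C=CC(C)(C)O2.[Li+] | intermediate
9 | (E)-3-(7-methoxy-2,2-dimethyl-2H-chromen-6-yl)prop-2-enal | COc1cc2c(cc1/C=C/C=O)C=CC(C)(C)O2 | intermediate
10 | (7-methoxy-2,2-dimethyl-2H-chromen-6-yl)magnesium bromide | COc1cc2c(cc1[Mg]Br)C=CC(C)(C)O2 | intermediate
11 | bromomagnesium (E)-1,3-bis(7-methoxy-2,2-dimethyl-2H-chromen-6-yl)prop-2-en-1-olate (racemic), drawn as its ions | COc1cc2c(cc1/C=C/C([O-])c1cc3c(cc1OC)OC(C)(C)C=C3)C=CC(C)(C)O2.[Mg+2].[Br-] | intermediate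
12 | rac-(E)-1,3-bis(7-methoxy-2,2-dimethyl-2H-chromen-6-yl)prop-2-en-1-yl acetate | COc1cc2c(cc1/C=C/C(OC(C)=O)c1cc3c(cc1OC)OC(C)(C)C=C3)C=CC(C)(C)O2 | intermediate
13 | bis(phenylsulfonyl)methane | O=S(=O)(CS(=O)(=O)c1ccccc1)c1ccccc1 | starting material
14 | [syn,syn-η3-1,3-bis(7-methoxy-2,2-dimethyl-2H-chromen-6-yl)allyl][(R)-iPr-PHOX]palladium acetate, divalent palladium, drawn as its ionic components | COc1cc2c(cc1[CH-]/C=C/c1cc3c(cc1OC)OC(C)(C)C=C3)C=CC(C)(C)O2.[Pd+2].CC(C)[C@@H]1COC(=N1)c1ccccc1P(c1ccccc1)c1ccccc1.CC(=O)[O-] | intermediate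
15 | (S,E)-1,3-bis(7-methoxy-2,2-dimethyl-2H-chromen-6-yl)-4,4-bis(phenylsulfonyl)but-1-ene | COc1cc2c(cc1/C=C/[C@H](C(S(=O)(=O)c1ccccc1)S(=O)(=O)c1ccccc1)c1cc3c(cc1OC)OC(C)(C)C=C3)C=CC(C)(C)O2 | intermediate
16 | (S,E)-1,3-bis(7-methoxy-2,2-dimethyl-2H-chromen-6-yl)-4-(phenylsulfonyl)but-1-ene | COc1cc2c(cc1/C=C/[C@H](CS(=O)(=O)c1ccccc1)c1cc3c(cc1OC)OC(C)(C)C=C3)C=CC(C)(C)O2 | intermediate
17 | (S,E)-1,3-bis(7-methoxy-2,2-dimethyl-2H-chromen-6-yl)but-1-ene | COc1cc2c(cc1/C=C/[C@H](C)c1cc3c(cc1OC)OC(C)(C)C=C3)C=CC(C)(C)O2 | target

**Count**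

Total steps: 5. Longest linear sequence: 5 steps (steps 1 to 5; bromochromene 5 enters in both step 2 and step 3).

**Steps most likely to fail**

Step 4. The electron-rich acetate may ionise without the metal, and the adduct may re-ionise at palladium by loss of the bis-sulfonyl carbanion; both processes would erode the enantiomeric purity. The ortho-methoxy groups may also slow attack on the allyl complex. The fallback sets out from 5 and rejoins the route at 17. Suzuki–Miyaura coupling of 5 with potassium vinyltrifluoroborate (PdCl2(dppf), Cs2CO3, THF–H2O, 80 °C) should give 7-methoxy-2,2-dimethyl-6-vinyl-2H-chromene F1. Nickel-catalysed asymmetric hydrovinylation of F1 (ethene at 1 atm, [Ni(C3H5)Br]2, the antipode of a binaphthol-derived phosphoramidite ligand that leads to the S product, Na[B(3,5-(CF3)2C6H3)4], CH2Cl2, −70 °C) should give (S)-6-(but-3-en-2-yl)-7-methoxy-2,2-dimethyl-2H-chromene F2. Cross-metathesis of F2 with F1 (second-generation Hoveyda–Grubbs catalyst, 1,4-benzoquinone, CH2Cl2, 40 °C) should then give 17 with the E alkene.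

Step 3. Magnesium insertion into the electron-rich aryl bromide may be sluggish or accompanied by biaryl homocoupling. The doubly activated acetate may also ionise during quench or chromatography, leading to hydrolysis or Friedel–Crafts oligomerisation at the electron-rich C8 positions, and O-acylation of the hindered magnesium alkoxide may stay incomplete. The fallback sets out from 5 and rejoins the route at 12. Aryllithium 7, made from 5 as in step 2, is quenched in one run with DMF to give 7-methoxy-2,2-dimethyl-2H-chromene-6-carbaldehyde F3 and in another with N-methoxy-N-methylacetamide to give 1-(7-methoxy-2,2-dimethyl-2H-chromen-6-yl)ethan-1-one F4. Claisen–Schmidt condensation of F3 with F4 (KOH, EtOH, rt) should give (E)-1,3-bis(7-methoxy-2,2-dimethyl-2H-chromen-6-yl)prop-2-en-1-one F5. Luche reduction (NaBH4, CeCl3·7H2O, MeOH–THF, −20 °C) should give rac-(E)-1,3-bis(7-methoxy-2,2-dimethyl-2H-chromen-6-yl)prop-2-en-1-ol F6, which can be purified and stored. F6 is acetylated just before use (Ac2O, Et3N, catalytic DMAP, CH2Cl2, 0 °C) to give 12.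

Step 1. Ortho C-alkylation of the bromine-deactivated phenol may be slow, so that the enal oligomerises, and ring closure toward the position between the two oxygen substituents may give the angular regioisomer. The fallback sets out from 1 and rejoins the route at 5. O-Alkylation of 1 with 3-chloro-3-methylbut-1-yne (catalytic CuCl2·2H2O, DBU, MeCN, 0 °C) should give 1-bromo-2-methoxy-4-[(2-methylbut-3-yn-2-yl)oxy]benzene F7. Heating F7 in N,N-diethylaniline at 190 °C should give 5 by aromatic Claisen rearrangement, 1,5-hydrogen shift and oxa-6π electrocyclisation.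

**Further compounds**

F1 | step 4 | 7-methoxy-2,2-dimethyl-6-vinyl-2H-chromene | C=Cc1cc2c(cc1OC)OC(C)(C)C=C2
F2 | step 4 | (S)-6-(but-3-en-2-yl)-7-methoxy-2,2-dimethyl-2H-chromene | C=C[C@H](C)c1cc2c(cc1OC)OC(C)(C)C=C2
F3 | step 3 | 7-methoxy-2,2-dimethyl-2H-chromene-6-carbaldehyde | COc1cc2c(cc1C=O)C=CC(C)(C)O2
F4 | step 3 | 1-(7-methoxy-2,2-dimethyl-2H-chromen-6-yl)ethan-1-one | COc1cc2c(cc1C(C)=O)C=CC(C)(C)O2
F5 | step 3 | (E)-1,3-bis(7-methoxy-2,2-dimethyl-2H-chromen-6-yl)prop-2-en-1-one | COc1cc2c(cc1/C=C/C(=O)c1cc3c(cc1OC)OC(C)(C)C=C3)C=CC(C)(C)O2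
F6 | step 3 | rac-(E)-1,3-bis(7-methoxy-2,2-dimethyl-2H-chromen-6-yl)prop-2-en-1-ol | COc1cc2c(cc1/C=C/C(O)c1cc3c(cc1OC)OC(C)(C)C=C3)C=CC(C)(C)O2
F7 | step 1 | 1-bromo-2-methoxy-4-[(2-methylbut-3-yn-2-yl)oxy]benzene | COc1cc(OC(C)(C)C#C)ccc1Br
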